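The oxolane of the target has CH2 groups at C2 and C5 and carries the carbinol carbon C7 on C4, next to the benzyl-bearing C3. That pattern is cut at C2–C3 and C4–C5, which leads back to the methylene acetal of an (E)-allylic 1,2-diol. In one operation, tin tetrachloride should turn this (S,E)-alkenyl dioxolane into the trans oxolane aldehyde: both C–C bonds form, the ring closes, C3 is set by chirality transfer, C4 by equilibration, and C7 appears as a formyl group. The precursor carries ring A as a phenyl pivalate, not an aryl ether, to keep the arene out of the cationic chemistry. Aryl Grignard addition and one methanolysis finish the synthesis.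

Key step: step 4

Remark: the labels O1, C2, C3 (benzyl-bearing), C4 (C7-bearing), C5 and C7 are those of the target and are kept for all intermediates; ring A is the arene of the benzyl group, ring B the arene on C7.
Remark: in the chair model the (S)-carbinol with the (E)-alkene and a pseudo-equatorial tin-bound oxygen delivers the (R)-configured C3 of the target, so (S)-but-3-ene-1,2-diol is the correct enantiomer.
Remark: tin tetrachloride (step 4) and potassium carbonate (step 7) promote their steps without entering the balanced equations and are removed only at aqueous work-up.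

Step 1
Reactants: 1 eugenol (4-allyl-2-methoxyphenol)
Product: 2 4-allyl-2-methoxyphenyl pivalate
Conditions: PivCl, Et3N, 4-(dimethylamino)pyridine (cat.), CH2Cl2, 0 °C → rt
Reagents that add atoms: pivaloyl chloride, CC(C)(C)C(=O)Cl
Why: Amine-catalysed O-acylation of the phenol (nucleophilic acyl substitution) should be clean, and it replaces the electron-releasing, tin-labile ether function by an ester that survives steps 3 to 6.

Step 2
Reactants: 3 (S)-but-3-ene-1,2-diol; 4 dimethoxymethane
Product: 5 (S)-4-vinyl-1,3-dioxolane
Conditions: p-toluenesulfonic acid monohydrate (cat.), CH2Cl2, reflux over 4 Å molecular sieves; distillation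
Reagents that add atoms: none
Why: Acid-catalysed transacetalisation closes the five-membered methylene acetal once methanol is removed, and no bond to the stereocentre is broken, so it stays (S).

Step 3
Reactants: 2 4-allyl-2-methoxyphenyl pivalate (2 equiv); 5 (S)-4-vinyl-1,3-dioxolane
Product: 6 (4S)-4-[(1E)-3-(3-methoxy-4-pivaloyloxyphenyl)prop-1-en-1-yl]-1,3-dioxolane
Conditions: second-generation Grubbs catalyst RuCl2(=CHPh)(PCy3)(H2IMes) (3 mol%), 1,4-benzoquinone (10 mol%), CH2Cl2, 40 °C
Reagents that add atoms: none
Why: Olefin cross-metathesis of a readily dimerising allylarene with an allylic acetal branched at the allylic carbon should favour the cross product as the (E)-alkene under thermodynamic control, while benzoquinone suppresses migration of the allyl double bond by ruthenium hydrides; the stereocentre is not touched.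

Step 4
Reactants: 6 (4S)-4-[(1E)-3-(3-methoxy-4-pivaloyloxyphenyl)prop-1-en-1-yl]-1,3-dioxolane
Product: 9 (3R,4R)-4-[(3-methoxy-4-pivaloyloxyphenyl)methyl]oxolane-3-carbaldehyde, via tin-bound oxocarbenium ion 7 (not isolated), via enol oxocarbenium ion 8 (not isolated)
Conditions: SnCl4 (2 equiv), CH2Cl2, −78 → −20 °C; Et3N, then H2O
Reagents that add atoms: none
Why: SnCl4 binds the allylic acetal oxygen and opens the dioxolane to the O1=C2H2 oxocarbenium ion 7, whose chair 2-oxonia-[3,3] shift (or the stepwise Prins addition and pinacol shift) joins C2 to the distal alkene carbon C3 and leaves the (E)-tin enolate and the new O1=C5H2 oxocarbenium ion of 8, which combine to form C4–C5. The closest known reaction type is the Lewis-acid Prins–pinacol rearrangement of 4-alkenyl-1,3-dioxolanes to 3-acyloxolanes, used here on a formaldehyde acetal with a secondary carbinol and a 1,2-disubstituted alkene. The only ring formed, the oxolane, closes at C4–C5 by a 5-(enolexo)-endo-trig attack of the enol carbon on the oxocarbenium carbon. C3 is controlled by the (S)-carbinol, which in the chair with the tin-bound oxygen pseudo-equatorial and the (E)-alkene substituent equatorial exposes one alkene face to C2 and so gives the (R) centre of the target, and C4 is controlled thermodynamically, since it is α to the formyl group and settles trans to the benzyl group through the tin enolate. The step needs the oxocarbenium ion to be taken by the alkene and not by chloride or by ring A, and it needs the allylic C–O bond and the product aldehyde to stay intact; the alkene sits in a six-atom array with the cation, while the pivalate makes ring A a poorer nucleophile than an aryl ether and cannot be dealkylated by tin, and the low temperature limits Friedel–Crafts attack on the tin-bound aldehyde.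

Step 5
Reactants: 10 4-bromo-2-methoxyphenol
Product: 11 (4-bromo-2-methoxyphenoxy)(tert-butyl)dimethylsilane
Conditions: TBSCl, imidazole, DMF, rt
Reagents that add atoms: tert-butyldimethylsilyl chloride, CC(C)(C)[Si](C)(C)Cl
Why: Imidazole-mediated silylation of the phenol (silyl ether formation) removes the acidic proton before magnesium insertion and gives a group that falls off together with the pivalate in step 7.

Step 6
Reactants: 9 (3R,4R)-4-[(3-methoxy-4-pivaloyloxyphenyl)methyl]oxolane-3-carbaldehyde; 11 (4-bromo-2-methoxyphenoxy)(tert-butyl)dimethylsilane (1.4 equiv)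
Product: 13 4-{[(3R,4R)-4-[(R)-[4-(tert-butyldimethylsilyloxy)-3-methoxyphenyl](hydroxy)methyl]oxolan-3-yl]methyl}-2-methoxyphenyl pivalate, via arylmagnesium bromide 12 (not isolated)
Conditions: Mg turnings (I2-activated), THF, 45 °C; then 9, THF, −78 °C; sat. aq. NH4Cl
Reagents that add atoms: none
Why: Grignard 1,2-addition to the aldehyde should outpace attack on the hindered aryl pivalate at −78 °C, and the new C7 centre should arise mainly as (R) by Felkin–Anh attack anti to the branched C3 substituent of C4, which is also the face left open by a magnesium chelate between the carbonyl oxygen and O1.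

Step 7
Reactants: 13 4-{[(3R,4R)-4-[(R)-[4-(tert-butyldimethylsilyloxy)-3-methoxyphenyl](hydroxy)methyl]oxolan-3-yl]methyl}-2-methoxyphenyl pivalate
Product: 14 4-{[(3R,4R)-4-[(R)-hydroxy(4-hydroxy-3-methoxyphenyl)methyl]oxolan-3-yl]methyl}-2-methoxyphenol
Conditions: K2CO3, MeOH, rt; aq. NH4Cl
Reagents that add atoms: none
Why: Base-mediated methanolysis should cleave the aryl pivalate by transesterification and the aryl silyl ether by attack of methoxide at silicon in one operation, without hydrogenolysis or acid near the benzylic C7–OH and without touching any stereocentre.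

Compound list
1 | eugenol (4-allyl-2-methoxyphenol) | COc1cc(CC=C)ccc1O | starting material
2 | 4-allyl-2-methoxyphenyl pivalate | COc1cc(CC=C)ccc1OC(=O)C(C)(C)C | intermediate
3 | (S)-but-3-ene-1,2-diol | OC[C@@H](O)C=C | starting material
4 | dimethoxymethane | COCOC | starting material
5 | (S)-4-vinyl-1,3-dioxolane | C=C[C@H]1COCO1 | intermediate
6 | (4S)-4-[(1E)-3-(3-methoxy-4-pivaloyloxyphenyl)prop-1-en-1-yl]-1,3-dioxolane | COc1cc(C/C=C/[C@H]2COCO2)ccc1OC(=O)C(C)(C)C | intermediate
7 | tin-bound oxocarbenium ion: (S,E)-allylic tin alkoxide whose primary oxygen O1 carries the CH2=O(+) unit (not isolated) | COc1cc(C/C=C/[C@H](O[Sn-](Cl)(Cl)(Cl)Cl)C[O+]=C)ccc1OC(=O)C(C)(C)C | intermediate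
8 | enol oxocarbenium ion: (E)-tin enolate at C4=C7 with (R)-configured C3 and the O1=C5H2 oxocarbenium unit (not isolated) | C=[O+]C[C@H](Cc1ccc(OC(=O)C(C)(C)C)c(OC)c1)/C=C/O[Sn-](Cl)(Cl)(Cl)Cl | intermediate
9 | (3R,4R)-4-[(3-methoxy-4-pivaloyloxyphenyl)methyl]oxolane-3-carbaldehyde (trans) | COc1cc(C[C@H]2COC[C@@H]2C=O)ccc1OC(=O)C(C)(C)C | intermediate
10 | 4-bromo-2-methoxyphenol | COc1cc(Br)ccc1O | starting material
11 | (4-bromo-2-methoxyphenoxy)(tert-butyl)dimethylsilane | COc1cc(Br)ccc1O[Si](C)(C)C(C)(C)C | intermediate
12 | [4-(tert-butyldimethylsilyloxy)-3-methoxyphenyl]magnesium bromide (not isolated) | COc1cc([Mg]Br)ccc1O[Si](C)(C)C(C)(C)C | intermediate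
13 | 4-{[(3R,4R)-4-[(R)-[4-(tert-butyldimethylsilyloxy)-3-methoxyphenyl](hydroxy)methyl]oxolan-3-yl]methyl}-2-methoxyphenyl pivalate | COc1cc(C[C@H]2COC[C@@H]2[C@@H](O)c2ccc(O[Si](C)(C)C(C)(C)C)c(OC)c2)ccc1OC(=O)C(C)(C)C | intermediate
14 | 4-{[(3R,4R)-4-[(R)-hydroxy(4-hydroxy-3-methoxyphenyl)methyl]oxolan-3-yl]methyl}-2-methoxyphenol | COc1cc(C[C@H]2COC[C@@H]2[C@@H](O)c2ccc(O)c(OC)c2)ccc1O | target

Total step count: 7. Longest linear sequence: 5 steps (3 → 5 → 6 → 9 → 13 → 14).

Steps most likely to fail

1. Step 4. The tin-bound oxocarbenium ion may be intercepted by chloride, or the allylic C–O bond may ionise, before the unactivated 1,2-disubstituted alkene engages. A chair with the tin-bound oxygen axial may compete and erode the transfer of chirality to C3. Ring A may also attack the tin-bound aldehyde in a Friedel–Crafts sense. The fallback sets out from 2 and comes back at 9; it builds C3 by catalyst control and the ring by etherification. Cross-metathesis of 2 with (Z)-but-2-ene-1,4-diyl bis(methyl carbonate) (second-generation Grubbs catalyst, CH2Cl2, 40 °C) would give (E)-4-(3-methoxy-4-pivaloyloxyphenyl)but-2-en-1-yl methyl carbonate F1; the alkene geometry is not critical here. Iridium-catalysed asymmetric allylic alkylation with dimethyl malonate ([Ir(cod)Cl]2, binaphthol-derived chiral phosphoramidite ligand, THF, rt; the ligand enantiomer that gives the (S)-branched product) would give dimethyl 2-[(2S)-1-(3-methoxy-4-pivaloyloxyphenyl)but-3-en-2-yl]propanedioate F2. Ozonolysis (O3, CH2Cl2–MeOH, −78 °C) with NaBH4 and then LiBH4 (THF, 0 °C, the hindered pivalate being expected to survive) would reduce the ozonide and both esters to (3R)-2-(hydroxymethyl)-3-[(3-methoxy-4-pivaloyloxyphenyl)methyl]butane-1,4-diol F3. Mitsunobu cyclodehydration (PPh3, DIAD, THF) would join the hydroxymethyl group on C3 to either hydroxymethyl group on C4 and give {(4R)-4-[(3-methoxy-4-pivaloyloxyphenyl)methyl]oxolan-3-yl}methanol F4 as a mixture at C4. Dess–Martin oxidation followed by DBU in CH2Cl2 would converge both epimers on the trans aldehyde 9.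

2. Step 6. Facial discrimination at the formyl group may be poor, so that both C7 epimers form, and part of the Grignard reagent may be consumed by the pivalate. The fallback sets out from the crude product of step 6 and comes back at 13; it replaces substrate control by catalyst control. The mixture of 13 and its C7 epimer, 4-{[(3R,4R)-4-[(S)-[4-(tert-butyldimethylsilyloxy)-3-methoxyphenyl](hydroxy)methyl]oxolan-3-yl]methyl}-2-methoxyphenyl pivalate F5, would be oxidised with Dess–Martin periodinane (CH2Cl2, NaHCO3, rt) to 4-{[(3R,4R)-4-[4-(tert-butyldimethylsilyloxy)-3-methoxybenzoyl]oxolan-3-yl]methyl}-2-methoxyphenyl pivalate F6, in which C4 stays trans because that is the stable arrangement next to the ketone. Reduction with BH3·SMe2 and (S)-1-methyl-3,3-diphenyltetrahydro-1H,3H-pyrrolo[1,2-c][1,3,2]oxazaborole ((S)-methyl-CBS catalyst, THF, −20 °C), with ring B as the large group, should then give the (7R)-alcohol 13.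

3. Step 3. The E selectivity may be incomplete and the allyl double bond may migrate into conjugation with ring A; any (Z)-alkene would pass into step 4 and lower the enantiomeric purity at C3. The fallback sets out from 2 and 5 and comes back at 6; it makes the alkene by olefination. Ozonolysis of 2 with NaBH4 work-up would give 4-(2-hydroxyethyl)-2-methoxyphenyl pivalate F7. Mitsunobu thioetherification with 1-phenyl-1H-tetrazole-5-thiol (PPh3, DIAD, THF) would give 2-methoxy-4-{2-[(1-phenyl-1H-tetrazol-5-yl)sulfanyl]ethyl}phenyl pivalate F8, and oxidation (H2O2, (NH4)6Mo7O24 cat., EtOH) would give 2-methoxy-4-{2-[(1-phenyl-1H-tetrazol-5-yl)sulfonyl]ethyl}phenyl pivalate F9. Ozonolysis of 5 (O3, CH2Cl2, −78 °C; PPh3) would give (R)-1,3-dioxolane-4-carbaldehyde F10, to be used at once. Julia–Kocienski olefination of F9 with F10 (KN(SiMe3)2, DME, −60 °C) should give 6 with high E selectivity.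

Further compounds
F1 | step 4 | (E)-4-(3-methoxy-4-pivaloyloxyphenyl)but-2-en-1-yl methyl carbonate | COC(=O)OC/C=C/Cc1ccc(OC(=O)C(C)(C)C)c(OC)c1
F2 | step 4 | dimethyl 2-[(2S)-1-(3-methoxy-4-pivaloyloxyphenyl)but-3-en-2-yl]propanedioate | COc1cc(C[C@H](C(C(=O)OC)C(=O)OC)C=C)ccc1OC(=O)C(C)(C)C
F3 | step 4 | (3R)-2-(hydroxymethyl)-3-[(3-methoxy-4-pivaloyloxyphenyl)methyl]butane-1,4-diol | COc1cc(C[C@H](C(CO)CO)CO)ccc1OC(=O)C(C)(C)C
F4 | step 4 | {(4R)-4-[(3-methoxy-4-pivaloyloxyphenyl)methyl]oxolan-3-yl}methanol (mixture at C4) | COc1cc(C[C@H]2COCC2CO)ccc1OC(=O)C(C)(C)C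
F5 | step 6 | 4-{[(3R,4R)-4-[(S)-[4-(tert-butyldimethylsilyloxy)-3-methoxyphenyl](hydroxy)methyl]oxolan-3-yl]methyl}-2-methoxyphenyl pivalate | COc1cc(C[C@H]2COC[C@@H]2[C@H](O)c2ccc(O[Si](C)(C)C(C)(C)C)c(OC)c2)ccc1OC(=O)C(C)(C)C
F6 | step 6 | 4-{[(3R,4R)-4-[4-(tert-butyldimethylsilyloxy)-3-methoxybenzoyl]oxolan-3-yl]methyl}-2-methoxyphenyl pivalate | COc1cc(C[C@H]2COC[C@@H]2C(=O)c2ccc(O[Si](C)(C)C(C)(C)C)c(OC)c2)ccc1OC(=O)C(C)(C)C
F7 | step 3 | 4-(2-hydroxyethyl)-2-methoxyphenyl pivalate | COc1cc(CCO)ccc1OC(=O)C(C)(C)C
F8 | step 3 | 2-methoxy-4-{2-[(1-phenyl-1H-tetrazol-5-yl)sulfanyl]ethyl}phenyl pivalate | COc1cc(CCSc2nnnn2-c2ccccc2)ccc1OC(=O)C(C)(C)C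
F9 | step 3 | 2-methoxy-4-{2-[(1-phenyl-1H-tetrazol-5-yl)sulfonyl]ethyl}phenyl pivalate | COc1cc(CCS(=O)(=O)c2nnnn2-c2ccccc2)ccc1OC(=O)C(C)(C)C
F10 | step 3 | (R)-1,3-dioxolane-4-carbaldehyde | O=C[C@H]1COCO1
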